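**Assumptions**
- The flavanone C‑2 in the target SMILES is (R), and I build that.
- 2,4‑Dihydroxybenzaldehyde iodinates at C‑5, as its bromination does.
- The hand of the BINOL ligand in Step 8 is chosen by trial to give the drawn enantiomer of the cyclohexene.

**Retrosynthetic overview**
1. The target is the flavanone and the Diels–Alder cyclohexene, all as hexa‑MOM ether (14 ← 13). The pyranone ring forms last, by asymmetric oxa‑Michael closure of a 2′‑hydroxychalcone (13 ← 12).
2. The chalcone comes from Claisen–Schmidt condensation of the Diels–Alder aldehyde 11 with acetophenone 8 (12 ← 11 + 8).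
3. The cyclohexene (ring 1) forms first, by the proposed exo‑selective, enantioselective Diels–Alder of diene‑aldehyde 6 with chalcone 10 (11 ← 6 + 10). It sets the 3,5‑cis‑diaryl, 4‑trans‑aroyl array.
4. Diene 6 comes from Suzuki coupling of iodoarene 3 with a dienyl‑Bpin (5), which is made by hydroboration of 2‑methylbutenyne (4). Chalcone 10 comes from 8 and 9.

---

**Step 1**
Reactants: 1 (2,4‑dihydroxybenzaldehyde)
Product: 2 (2,4‑dihydroxy‑5‑iodobenzaldehyde)
Conditions: NIS, MeCN, 0 °C → rt, 2 h
Reagents that add atoms: N‑iodosuccinimide, O=C1CCC(=O)N1I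
Why: Electrophilic aromatic iodination goes at C‑5, which is para to the 2‑OH, ortho to the 4‑OH and meta to CHO. No stereocenters are involved.

**Step 2**
Reactants: 2
Product: 3 (5‑iodo‑2,4‑bis(methoxymethoxy)benzaldehyde)
Conditions: NaH (2.5 equiv), MOMCl (2.4 equiv), DMF, 0 °C → rt, 3 h
Reagents that add atoms: chloromethyl methyl ether (MOMCl), ClCOC
Why: O‑alkylation of both phenoxides gives base‑stable MOM ethers that are removed at the end.

**Step 3**
Reactants: 4 (2‑methylbut‑1‑en‑3‑yne)
Product: 5 ((E)‑2‑(3‑methylbuta‑1,3‑dien‑1‑yl)‑4,4,5,5‑tetramethyl‑1,3,2‑dioxaborolane)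
Conditions: HBpin (1.1 equiv), Cp2Zr(H)Cl (5 mol %), CH2Cl2, 0 °C → rt, 12 h
Reagents that add atoms: pinacolborane, [H]B1OC(C)(C)C(C)(C)O1
Why: Zr‑catalysed hydroboration (Schwartz hydrozirconation/transmetalation) is chemoselective for the alkyne over the 1,1‑disubstituted alkene. Syn addition gives the E‑dienylboronate.

**Step 4**
Reactants: 3 (iodoarene), 5 (dienyl‑Bpin)
Product: 6 ((E)‑5‑(3‑methylbuta‑1,3‑dienyl)‑2,4‑bis(MOMO)benzaldehyde)
Conditions: Pd(PPh3)4 (5 mol %), K3PO4 (3 equiv), THF/H2O 4:1, 60 °C, 6 h
Reagents that add atoms: none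
Why: Suzuki–Miyaura coupling is stereoretentive, so the E‑diene is kept. The CHO and MOM groups survive the mild base.

**Step 5**
Reactants: 7 (2,4‑dihydroxyacetophenone)
Product: 8 (1‑[2‑hydroxy‑4‑(methoxymethoxy)phenyl]ethanone)
Conditions: MOMCl (1.1 equiv), DIPEA (1.3 equiv), CH2Cl2, 0 °C, 4 h
Reagents that add atoms: MOMCl, ClCOC
Why: The 4‑OH is much more acidic and is the more reactive phenol, while the 2‑OH is locked in an H‑bond to the C=O. This gives 4‑O‑selective protection.

**Step 6**
Reactants: 1 (2,4‑dihydroxybenzaldehyde)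
Product: 9 (2,4‑bis(methoxymethoxy)benzaldehyde)
Conditions: NaH (2.5 equiv), MOMCl (2.4 equiv), DMF, 0 °C → rt, 3 h
Reagents that add atoms: MOMCl, ClCOC
Why: Same O‑alkylation as Step 2.

**Step 7**
Reactants: 8, 9
Product: 10 ((E)‑3‑[2,4‑bis(MOMO)phenyl]‑1‑[2‑hydroxy‑4‑(MOMO)phenyl]prop‑2‑en‑1‑one)
Conditions: 50 % aq. KOH (10 equiv), EtOH, 0 °C → rt, 24 h; quench with AcOH to pH ~5
Reagents that add atoms: none (water is lost)
Why: Claisen–Schmidt aldol condensation gives the thermodynamic E‑enone. Any flavanone formed reverts under the basic conditions, and the MOM groups are base‑stable.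

**Step 8** (key step, proposed new)
Reactants: 6 (diene, 2 equiv), 10 (chalcone, 1 equiv)
Product: 11 (Diels–Alder adduct: cyclohexene with C1 methyl, C3 = 5‑formyl‑2,4‑bis(MOMO)phenyl, C4 = 2‑hydroxy‑4‑(MOMO)benzoyl, C5 = 2,4‑bis(MOMO)phenyl; C3 and C5 aryls cis, aroyl trans to both)
Conditions: 3,3′‑bis(2,4,6‑triisopropylphenyl)‑BINOL (30 mol %, using the enantiomer that gives 11) with B(OPh)3 (30 mol %), 4 Å MS, toluene, −10 → 25 °C, 72 h
Reagents that add atoms: none
Why: Proposed new method: a catalytic, enantio‑ and exo‑selective intermolecular Diels–Alder of an unprotected 2′‑hydroxychalcone with a 1‑aryl‑3‑methylbutadiene, going through a chiral BINOL‑boron chelate.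
- Exchange of PhO–B with the 2′‑OH of 10 gives a planar six‑membered O,O‑chelate. C=O→B binding lowers the enone LUMO.
- The bulky 3,3′‑aryl walls flank the boron‑bound carbonyl and block the endo quadrant. The diene therefore adds with the aroyl group exo, the β‑aryl (Ar3) tucked under the diene, and one enone face shielded by the BINOL wall.
- Regiochemistry follows the HOMO coefficients: the 4‑aryl and 2‑methyl donors make the CH2 terminus bond to Cβ.
- This sets C3, C4 and C5 together as 3,5‑cis aryls with the aroyl trans to both (the all‑equatorial array).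
- Any C4 epimer equilibrates to this all‑equatorial array in Step 9.
- Closest known reaction type: chiral Lewis acid/boron‑promoted Diels–Alder of 2′‑hydroxychalcones with dehydroprenyl arenes (biomimetic Morus adduct syntheses), combined with bulky‑Lewis‑acid exo control.

**Step 9**
Reactants: 11 (aldehyde), 8 (acetophenone)
Product: 12 (chalcone‑bearing adduct: 11 with the CHO replaced by CH=CH–C(=O)‑[2‑hydroxy‑4‑(MOMO)phenyl], E)
Conditions: 50 % aq. KOH (10 equiv), EtOH, 0 °C → rt, 24 h; quench with AcOH to pH ~5
Reagents that add atoms: none (water is lost)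
Why: Claisen–Schmidt condensation. The only enolizable ring stereocenter is C4, which is already in the thermodynamic all‑equatorial configuration, so C3, C4 and C5 are not scrambled.

**Step 10**
Reactants: 12
Product: 13 (hexa‑MOM flavanone, (2R))
Conditions: quinine‑ or quinidine‑derived 9‑amino‑epi‑thiourea bifunctional catalyst (20 mol %), toluene, 25 °C, 5 d; silica gel chromatography to remove any minor C‑2 epimer
Reagents that add atoms: none
Why: Catalyst‑controlled intramolecular oxa‑Michael (6‑endo) cyclization of the 2′‑phenol onto the enone creates the C‑2 stereocenter. The catalyst's pseudo‑enantiomer is chosen to give (2R). The remote cyclohexene stereocenters impose only a weak bias, and the two C‑2 epimers are diastereomers and hence separable.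

**Step 11**
Reactants: 13
Product: 14 (target)
Conditions: 3 M aq. HCl/MeOH/THF (1:3:3), 40 °C, 16 h
Reagents that add atoms: none (all six MOM groups are lost)
Why: Acidolysis of aryl MOM ethers, with methanol scavenging the MOM cation as CH2(OMe)2 to prevent hydroxymethylation of the resorcinols. The flavanone C‑2 (stable to acid) and the trisubstituted alkene survive these mild conditions.

---

**Compound list**
1 | 2,4‑dihydroxybenzaldehyde | O=Cc1ccc(O)cc1O | starting material
2 | 2,4‑dihydroxy‑5‑iodobenzaldehyde | O=Cc1cc(I)c(O)cc1O | intermediate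
3 | 5‑iodo‑2,4‑bis(methoxymethoxy)benzaldehyde | O=Cc1cc(I)c(OCOC)cc1OCOC | intermediate
4 | 2‑methylbut‑1‑en‑3‑yne | C=C(C)C#C | starting material
5 | (E)‑2‑(3‑methylbuta‑1,3‑dienyl)‑Bpin | C=C(C)/C=C/B1OC(C)(C)C(C)(C)O1 | intermediate
6 | (E)‑5‑(3‑methylbuta‑1,3‑dienyl)‑2,4‑bis(MOMO)benzaldehyde | C=C(C)/C=C/c1cc(C=O)c(OCOC)cc1OCOC | intermediate
7 | 2,4‑dihydroxyacetophenone | CC(=O)c1ccc(O)cc1O | starting material
8 | 1‑[2‑hydroxy‑4‑(MOMO)phenyl]ethanone | CC(=O)c1ccc(OCOC)cc1O | intermediate
9 | 2,4‑bis(methoxymethoxy)benzaldehyde | O=Cc1ccc(OCOC)cc1OCOC | intermediate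
10 | (E)‑chalcone (2′‑OH, 4′,2,4‑tri‑MOMO) | O=C(/C=C/c1ccc(OCOC)cc1OCOC)c1ccc(OCOC)cc1O | intermediate
11 | Diels–Alder adduct aldehyde | CC1=C[C@@H](c2cc(C=O)c(OCOC)cc2OCOC)[C@H](C(=O)c2ccc(OCOC)cc2O)[C@@H](c2ccc(OCOC)cc2OCOC)C1 | intermediate
12 | Chalcone‑bearing adduct | CC1=C[C@@H](c2cc(/C=C/C(=O)c3ccc(OCOC)cc3O)c(OCOC)cc2OCOC)[C@H](C(=O)c2ccc(OCOC)cc2O)[C@@H](c2ccc(OCOC)cc2OCOC)C1 | intermediate
13 | Hexa‑MOM flavanone | CC1=C[C@@H](c2cc([C@H]3CC(=O)c4ccc(OCOC)cc4O3)c(OCOC)cc2OCOC)[C@H](C(=O)c2ccc(OCOC)cc2O)[C@@H](c2ccc(OCOC)cc2OCOC)C1 | intermediate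
14 | Target (C35H30O10) | CC1=C[C@@H](c2cc([C@H]3CC(=O)c4ccc(O)cc4O3)c(O)cc2O)[C@H](C(=O)c2ccc(O)cc2O)[C@@H](c2ccc(O)cc2O)C1 | target

---

**Total steps:** 11.
**Longest linear sequence:** 7 steps (1 → 2 → 3 → 6 → 11 → 12 → 13 → 14, i.e. Steps 1, 2, 4, 8, 9, 10, 11).

**Three steps most likely to fail**

1. **Step 8 (proposed new Diels–Alder).** It may give endo adduct, low ee, or stall through product inhibition or competing Lewis‑acid binding to the aldehyde.
   - Fallback: use known chemistry on a different design that needs no exo control. Run a thermal or Lewis‑acid Diels–Alder of diene 6 with the ynone ArC≡C–C(=O)Ar′, then do a Stryker conjugate reduction of the resulting 1,4‑cyclohexadiene, then equilibrate C‑4 with base. This gives racemic 11. In Step 10 the enantiopure catalyst then makes the two cyclohexene enantiomers into separable diastereomeric flavanones, and the (2R)‑series diastereomer is isolated by HPLC.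

2. **Step 10 (asymmetric oxa‑Michael).** The electron‑rich 2,4‑dialkoxy chalcone is a poor, reversible Michael acceptor, so conversion or diastereoselectivity may be low.
   - Fallback: cyclize non‑selectively (NaOAc, EtOH, reflux) to the C‑2 epimer mixture and separate the desired (2R) diastereomer by preparative HPLC. This replaces catalyst control with resolution.

3. **Step 11 (global removal of six MOM groups).** It risks hydroxymethylation, oligomerization or alkene/flavanone damage.
   - Fallback: change the protecting‑group strategy to benzyl ethers. Use BnBr in place of MOMCl in Steps 2, 5 and 6, carry them through, and remove them at the end with BCl3 and pentamethylbenzene (cation scavenger) at −78 °C. This avoids Brønsted acid, and with no hydrogenolysis the alkene is spared.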